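## Retrosynthetic overview

1. Target ⇐ late Schenck ene reaction (Z-C6=C7 olefin → C6–OH / C7=CH2), after a Pd-mediated carbonylative lactonisation (C16 from CO) and face-selective hydrogenation (C15).
2. Cyclohexane ⇐ intermolecular Diels–Alder of a C1=C10–C11(OEt)=C12 diene (from the C10 ketone) with methyl vinyl ketone.
3. Oxonene plus oxolanone ⇐ key step: a copper carbenoid → oxonium ylide → [2,3]-sigmatropic three-carbon ring expansion of a 2,6-cis-oxanyl diazoketone, in place of the usual RCM or Nozaki–Hiyama–Kishi closure of the nine-membered ring.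
4. Oxane ⇐ vinylsilane-terminated Prins cyclisation of a β-alkoxyacrylate, then epoxidation and trans-diaxial hydrolysis for the C3/C4 diol.
5. Ring order: oxane → oxonene and oxolane together → cyclohexane → lactone. All stereochemistry is relayed from one carbinol centre set by asymmetric propargylation of methacrolein.

Assumption: locants C1–C16 are the usual eunicellin locants of the target (ether bridge C2–O–C9, lactone C16(=O)–O–C3, octanoate on C4, OH on C6, methylidene on C7, carbinol C11).
Assumption: in step 1 the antipode of the ligand is the one that delivers the (S)-alcohol 3.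

## Route

Step 1
Reactants: 1 methacrolein; 2 TMS-propargyl pinacolboronate
Product: 3 (3S)-2-methyl-6-(trimethylsilyl)hex-1-en-5-yn-3-ol
Conditions: Cu(O2CCHMe2)2 (5 mol%), MeO-BIBOP (6 mol%), LiOtBu (8 mol%), THF, −30 °C; H2O work-up
Reagents that add atoms: none
Why: Catalytic asymmetric propargylation: boron-to-copper exchange gives a chiral allenylcopper that adds to the aldehyde by SE2′, so the silylalkyne ends distal and the ligand fixes the S carbinol, the only reagent-controlled stereocentre of the route.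

Step 2
Reactants: 3
Product: 4 (3S,5Z)-2-methyl-6-(trimethylsilyl)hepta-1,5-dien-3-ol
Conditions: i-Bu2AlH (2.2 equiv), hexane–Et2O, 0 → 45 °C; MeLi (1.1 equiv), 0 °C; MeI, THF, rt; H2O work-up
Reagents that add atoms: iodomethane, CI
Why: Silicon-directed cis-hydroalumination places aluminium on the silyl-bearing carbon and the alanate formed with MeLi is methylated by MeI with retention (hydroalumination–alkylation of a 1-silylalkyne), giving the trisubstituted vinylsilane without touching the carbinol centre.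

Step 3
Reactants: 4; 5 ethyl propiolate
Product: 6 ethyl (2E)-3-{[(3S,5Z)-2-methyl-6-(trimethylsilyl)hepta-1,5-dien-3-yl]oxy}prop-2-enoate
Conditions: N-methylmorpholine (cat.), CH2Cl2, rt
Reagents that add atoms: none
Why: Amine-catalysed oxa-Michael addition of the secondary alcohol to the ynoate gives the E β-alkoxyacrylate (vinylogous carbonate) and leaves the stereocentre untouched.

Step 4
Reactants: 6
Product: 7 ethyl 2-[(2S,6S)-3-methyl-6-(prop-1-en-2-yl)-3,6-dihydro-2H-pyran-2-yl]acetate
Conditions: CF3CO2H (5 equiv), CH2Cl2, −40 → 0 °C; then H2O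
Reagents that add atoms: none
Why: Proposed new method: C-protonation of the β-alkoxyacrylate gives an oxocarbenium ion that is captured by ipso attack of the vinylsilane (β-silyl cation, then loss of silicon fixes the C3=C4 olefin) through a chair transition state with both substituents equatorial, so C2 forms cis to C6; the closest known reaction types are the acid-promoted Prins cyclisation of vinylogous carbonates and the vinylsilane-terminated (silyl-Prins) oxocarbenium cyclisation to 3,6-dihydro-2H-pyrans.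

Step 5
Reactants: 7
Product: 10 (3aS,5S,7R,7aS)-7-hydroxy-7a-methyl-5-(prop-1-en-2-yl)hexahydro-2H-furo[3,2-b]pyran-2-one, via epoxide 8 (not isolated), via diol ester 9 (not isolated)
Conditions: mCPBA (1.05 equiv), CH2Cl2, −10 °C; then 5% aq. HClO4, THF, rt
Reagents that add atoms: mCPBA, O=C(OO)c1cccc(Cl)c1; water, O
Why: Prilezhaev epoxidation selects the trisubstituted ring olefin, and acid-catalysed trans-diaxial (Fürst–Plattner) hydrolysis gives the same 3,4-diaxial diol from either oxirane face (as with the limonene oxides), setting C3–OH cis and C4–OH trans to the C2 side chain, after which the cis tertiary hydroxyl lactonises onto the ester.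

Step 6
Reactants: 10
Product: 13 2-[(2S,3R,4R,6S)-3,4-bis(tert-butyldimethylsilyloxy)-3-methyl-6-(prop-1-en-2-yl)oxan-2-yl]acetic acid, via lithium carboxylate 11 (not isolated), via silyl ester 12 (not isolated)
Conditions: LiOH, THF–H2O, rt, evaporate; TBSOTf (4 equiv), 2,6-lutidine, CH2Cl2, 0 → 40 °C; AcOH–H2O–THF, rt
Reagents that add atoms: lithium hydroxide, [Li+].[OH-]; TBSOTf, CC(C)(C)[Si](C)(C)OS(=O)(=O)C(F)(F)F
Why: Lactone saponification followed by exhaustive silyl triflate silylation caps the secondary C4 and tertiary C3 hydroxyls while the acid is held as a labile silyl ester that dilute aqueous acetic acid then cleaves, so relactonisation is impossible and no stereocentre is touched.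

Step 7
Reactants: 13
Product: 15 1-diazo-3-[(2S,3R,4R,6S)-3,4-bis(tert-butyldimethylsilyloxy)-3-methyl-6-(prop-1-en-2-yl)oxan-2-yl]propan-2-one, via mixed anhydride 14 (not isolated)
Conditions: i-BuOCOCl, Et3N, Et2O, 0 °C; then CH2N2, Et2O, 0 °C → rt
Reagents that add atoms: diazomethane, C=[N+]=[N-]; isobutyl chloroformate, CC(C)COC(=O)Cl (in 14 only)
Why: Acylation of diazomethane by the mixed carbonic anhydride (first stage of the Arndt–Eistert protocol) gives the α-diazoketone under non-acidic conditions that spare the silyl ethers and the olefin.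

Step 8
Reactants: 15
Product: 17 (5Z)-2,3-bis(tert-butyldimethylsilyloxy)-2,6-dimethyl-11-oxabicyclo[6.2.1]undec-5-en-9-one, via oxonium ylide 16 (not isolated)
Conditions: Cu(CF3COCHCOCF3)2 (5 mol%), CH2Cl2, reflux
Reagents that add atoms: none
Why: The copper carbenoid is trapped by the ring oxygen to give a bicyclic oxonium ylide whose suprafacial [2,3]-sigmatropic rearrangement onto the cis isopropenyl group inserts three carbons into the oxane, creating in one step the nine-membered ring, the oxolanone, the C9 centre (bridge cis to C2, dictated by the 2,6-cis oxane) and the Z C6=C7 olefin (the minor E isomer is removed by chromatography).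

Step 9
Reactants: 17
Product: 18 (5Z)-2,3-bis(tert-butyldimethylsilyloxy)-2,6-dimethyl-11-oxabicyclo[6.2.1]undeca-5,9-dien-9-yl trifluoromethanesulfonate
Conditions: NaN(SiMe3)2, PhNTf2, THF, −78 °C
Reagents that add atoms: N-phenylbis(trifluoromethanesulfonimide), O=S(=O)(N(c1ccccc1)S(=O)(=O)C(F)(F)F)C(F)(F)F
Why: Kinetic deprotonation at the C1 methylene (not at the bridgehead C9–H) and O-sulfonylation of the enolate give the C1=C10 enol triflate regioselectively.

Step 10
Reactants: 18; 19 tributyl(1-ethoxyvinyl)stannane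
Product: 20 (5Z)-9-(1-ethoxyethenyl)-2,3-bis(tert-butyldimethylsilyloxy)-2,6-dimethyl-11-oxabicyclo[6.2.1]undeca-5,9-diene
Conditions: Pd(PPh3)4 (5 mol%), LiCl, THF, 65 °C
Reagents that add atoms: none
Why: Stille coupling of the enol triflate with the α-ethoxyvinylstannane installs C11 and C12 and gives the electron-rich 2-ethoxy-1,3-diene C1=C10–C11(OEt)=C12.

Step 11
Reactants: 20; 21 methyl vinyl ketone
Product: 23 C14-acetyl tricyclic enol ether (single epimer), via cycloadduct epimer mixture 22 (not isolated)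
Conditions: 21 (10 equiv), BHT (cat.), toluene, 120 °C, sealed tube; then K2CO3 (cat.), MeOH, rt
Reagents that add atoms: none
Why: Intermolecular Diels–Alder reaction with para regiochemistry (acetyl on C14, 1,4 to the ethoxy carbon) in which the dienophile adds to the diene face opposite the nine-membered ring and so fixes C1, after which base equilibration through the acetyl enolate converges the exo/endo adducts to the equatorial C14 epimer (acetyl trans to C2).

Step 12
Reactants: 23
Product: 24 C14 isopropenyl triflate (C10=C11 enol ether retained)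
Conditions: KN(SiMe3)2, PhNTf2, THF, −78 °C
Reagents that add atoms: N-phenylbis(trifluoromethanesulfonimide), O=S(=O)(N(c1ccccc1)S(=O)(=O)C(F)(F)F)C(F)(F)F
Why: Kinetic enolisation of the methyl ketone toward the methyl group and O-triflation give the terminal vinyl triflate while the base-stable enol ether masks C11 and C14 is not epimerised.

Step 13
Reactants: 24
Product: 25 C11 ketone (cis-fused, vinyl triflate retained)
Conditions: 1 M aq. HCl (cat.), THF, 0 °C → rt
Reagents that add atoms: water, O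
Why: Acid hydrolysis of the enol ether unmasks the C11 ketone, and protonation/equilibration at the α-carbon C10 gives the thermodynamically preferred cis ring fusion (H1 and H10 cis) while the C3 oxygen is still silylated and cannot add across the C6=C7 olefin.

Step 14
Reactants: 25
Product: 26 C11 tertiary alcohol (11R)
Conditions: MeMgCl, CeCl3, THF, −78 °C; H2O
Reagents that add atoms: methylmagnesium chloride, C[Mg]Cl
Why: Non-basic organocerium 1,2-addition in which methyl attacks axially from the convex face, the other face being screened by the axial C10–C9 bond of the oxolane, so the C11 hydroxyl ends cis to C9 as in the target; the vinyl triflate is inert.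

Step 15
Reactants: 26
Product: 27 C3,C4,C11-triol vinyl triflate
Conditions: HF·pyridine, pyridine, THF, 0 → 40 °C
Reagents that add atoms: none
Why: Buffered fluoride desilylation cleaves the secondary and tertiary silyl ethers without touching the vinyl triflate and without the strong acid that would trigger transannular etherification of the free C3 hydroxyl.

Step 16
Reactants: 27; 28 octanoyl chloride
Product: 29 C4 octanoate
Conditions: pyridine, DMAP (cat.), CH2Cl2, 0 °C
Reagents that add atoms: none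
Why: Nucleophile-catalysed acylation is selective for the only secondary hydroxyl (C4), the tertiary C3 and C11 hydroxyls being unreactive.

Step 17
Reactants: 29
Product: 30 α-methylidene lactone (C15=CH2, seven-membered C16 lactone to O–C3)
Conditions: Pd(PPh3)4 (10 mol%), CO (1 atm), Et3N, MeCN, 65 °C
Reagents that add atoms: carbon monoxide, [C-]#[O+]
Why: Oxidative addition of the vinyl triflate to zerovalent palladium, CO insertion and intramolecular capture of the acylpalladium by the proximal tertiary C3 hydroxyl (carbonylative lactonisation of a hydroxy vinyl triflate) close the lactone with C16 supplied by CO, the C11 hydroxyl being trans-disposed and unable to reach.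

Step 18
Reactants: 30
Product: 31 C15-methyl lactone (15R) with Z C6=C7 olefin
Conditions: H2 (1 atm), RhCl(PPh3)3 (15 mol%), benzene, rt
Reagents that add atoms: none
Why: Homogeneous hydrogenation reduces only the 1,1-disubstituted conjugated olefin (the trisubstituted ring olefin is inert), and H2 adds to the lactone face bearing H14, anti to the pseudo-axial C3–C4 bond, which places the C15 methyl cis to C13 as required.

Step 19
Reactants: 31
Product: 33 target, via C6 hydroperoxide 32 (not isolated)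
Conditions: O2, visible light, tetraphenylporphyrin (cat.), CH2Cl2, 0 °C; then PPh3
Reagents that add atoms: dioxygen, O=O
Why: Schenck ene reaction in which singlet oxygen attacks C6 on the exo face of the Z olefin (anti to the C1–C10 bridge) and abstracts hydrogen from the C7 methyl, the ring allylic C–H bonds being unable to align, which moves the double bond exocyclic and sets 6S before phosphine reduction of the hydroperoxide.

## Compound list

1 | methacrolein (2-methylprop-2-enal) | C=C(C)C=O | starting material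
2 | TMS-propargyl pinacolboronate, trimethyl[3-(4,4,5,5-tetramethyl-1,3,2-dioxaborolan-2-yl)prop-1-yn-1-yl]silane | C[Si](C)(C)C#CCB1OC(C)(C)C(C)(C)O1 | starting material
3 | (3S)-2-methyl-6-(trimethylsilyl)hex-1-en-5-yn-3-ol | C=C(C)[C@@H](O)CC#C[Si](C)(C)C | intermediate
4 | (3S,5Z)-2-methyl-6-(trimethylsilyl)hepta-1,5-dien-3-ol | C=C(C)[C@@H](O)C/C=C(/C)[Si](C)(C)C | intermediate
5 | ethyl propiolate | C#CC(=O)OCC | starting material
6 | ethyl (2E)-3-{[(3S,5Z)-2-methyl-6-(trimethylsilyl)hepta-1,5-dien-3-yl]oxy}prop-2-enoate | C=C(C)[C@@H](O/C=C/C(=O)OCC)C/C=C(/C)[Si](C)(C)C | intermediate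
7 | ethyl 2-[(2S,6S)-3-methyl-6-(prop-1-en-2-yl)-3,6-dihydro-2H-pyran-2-yl]acetate (2,6-cis) | C1[C@@H](C(C)=C)O[C@@H](CC(=O)OCC)C(C)=C1 | intermediate
8 | epoxide: ethyl 2-[(2S,4S)-1-methyl-4-(prop-1-en-2-yl)-3,7-dioxabicyclo[4.1.0]heptan-2-yl]acetate, both oxirane faces | C1[C@@H](C(C)=C)O[C@@H](CC(=O)OCC)C2(C)OC12 | intermediate
9 | diol ester: ethyl 2-[(2S,3S,4R,6S)-3,4-dihydroxy-3-methyl-6-(prop-1-en-2-yl)oxan-2-yl]acetate (3,4-trans-diaxial diol) | C1[C@@H](C(C)=C)O[C@@H](CC(=O)OCC)[C@@](C)(O)[C@@H]1O | intermediate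
10 | (3aS,5S,7R,7aS)-7-hydroxy-7a-methyl-5-(prop-1-en-2-yl)hexahydro-2H-furo[3,2-b]pyran-2-one | C1[C@@H](C(C)=C)O[C@H]2CC(=O)O[C@@]2(C)[C@@H]1O | intermediate
11 | lithium 2-[(2S,3S,4R,6S)-3,4-dihydroxy-3-methyl-6-(prop-1-en-2-yl)oxan-2-yl]acetate | C1[C@@H](C(C)=C)O[C@@H](CC(=O)[O-])[C@@](C)(O)[C@@H]1O.[Li+] | intermediate
12 | tert-butyldimethylsilyl 2-[(2S,3R,4R,6S)-3,4-bis(tert-butyldimethylsilyloxy)-3-methyl-6-(prop-1-en-2-yl)oxan-2-yl]acetate | C1[C@@H](C(C)=C)O[C@@H](CC(=O)O[Si](C)(C)C(C)(C)C)[C@@](C)(O[Si](C)(C)C(C)(C)C)[C@@H]1O[Si](C)(C)C(C)(C)C | intermediate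
13 | 2-[(2S,3R,4R,6S)-3,4-bis(tert-butyldimethylsilyloxy)-3-methyl-6-(prop-1-en-2-yl)oxan-2-yl]acetic acid | C1[C@@H](C(C)=C)O[C@@H](CC(=O)O)[C@@](C)(O[Si](C)(C)C(C)(C)C)[C@@H]1O[Si](C)(C)C(C)(C)C | intermediate
14 | mixed isobutyl carbonic anhydride of 13 | C1[C@@H](C(C)=C)O[C@@H](CC(=O)OC(=O)OCC(C)C)[C@@](C)(O[Si](C)(C)C(C)(C)C)[C@@H]1O[Si](C)(C)C(C)(C)C | intermediate
15 | 1-diazo-3-[(2S,3R,4R,6S)-3,4-bis(tert-butyldimethylsilyloxy)-3-methyl-6-(prop-1-en-2-yl)oxan-2-yl]propan-2-one | C1[C@@H](C(C)=C)O[C@@H](CC(=O)C=[N+]=[N-])[C@@](C)(O[Si](C)(C)C(C)(C)C)[C@@H]1O[Si](C)(C)C(C)(C)C | intermediate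
16 | oxonium ylide: oxane oxygen bonded to the carbanionic C9 of a fused 3-oxo-oxolane, substituents as in 15 | C1[C@@H](C(C)=C)[O+]2[C@@H](CC(=O)[CH-]2)[C@@](C)(O[Si](C)(C)C(C)(C)C)[C@@H]1O[Si](C)(C)C(C)(C)C | intermediate
17 | (5Z)-2,3-bis(tert-butyldimethylsilyloxy)-2,6-dimethyl-11-oxabicyclo[6.2.1]undec-5-en-9-one (C10 ketone; C2, C3, C4, C9 arranged as in 33) | C1/C=C(C)\C[C@@H]2O[C@@H](CC2=O)[C@@](C)(O[Si](C)(C)C(C)(C)C)[C@@H]1O[Si](C)(C)C(C)(C)C | intermediate
18 | C1=C10 enol triflate of 17, (5Z)-2,3-bis(tert-butyldimethylsilyloxy)-2,6-dimethyl-11-oxabicyclo[6.2.1]undeca-5,9-dien-9-yl trifluoromethanesulfonate | C1/C=C(C)\C[C@@H]2O[C@@H](C=C2OS(=O)(=O)C(F)(F)F)[C@@](C)(O[Si](C)(C)C(C)(C)C)[C@@H]1O[Si](C)(C)C(C)(C)C | intermediate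
19 | tributyl(1-ethoxyvinyl)stannane | CCCC[Sn](CCCC)(CCCC)C(=C)OCC | starting material
20 | (5Z)-9-(1-ethoxyethenyl)-2,3-bis(tert-butyldimethylsilyloxy)-2,6-dimethyl-11-oxabicyclo[6.2.1]undeca-5,9-diene | C1/C=C(C)\C[C@@H]2O[C@@H](C=C2C(=C)OCC)[C@@](C)(O[Si](C)(C)C(C)(C)C)[C@@H]1O[Si](C)(C)C(C)(C)C | intermediate
21 | methyl vinyl ketone (but-3-en-2-one) | C=CC(C)=O | starting material
22 | Diels–Alder adduct, both C14 epimers: tricycle (oxonene, oxolane, cyclohexene) with C14 acetyl, C10=C11 enol ether (11-OEt), Z C6=C7, 3,4-bis-OTBS, C1–C14 bond anti to C3 | C1/C=C(C)\C[C@@H]2O[C@@H]([C@H]3C(CCC(OCC)=C32)C(C)=O)[C@@](C)(O[Si](C)(C)C(C)(C)C)[C@@H]1O[Si](C)(C)C(C)(C)C | intermediate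
23 | single C14 epimer of 22, acetyl trans to C2 (C1, C2, C3, C4, C9, C14 arranged as in 33) | C1/C=C(C)\C[C@@H]2O[C@@H]([C@H]3[C@@H](CCC(OCC)=C32)C(C)=O)[C@@](C)(O[Si](C)(C)C(C)(C)C)[C@@H]1O[Si](C)(C)C(C)(C)C | intermediate
24 | vinyl triflate of 23: C14–C(=CH2)OSO2CF3, C10=C11 enol ether retained | C1/C=C(C)\C[C@@H]2O[C@@H]([C@H]3[C@@H](CCC(OCC)=C32)C(=C)OS(=O)(=O)C(F)(F)F)[C@@](C)(O[Si](C)(C)C(C)(C)C)[C@@H]1O[Si](C)(C)C(C)(C)C | intermediate
25 | C11 ketone, cis-fused (H1/H10 cis), C14 isopropenyl triflate, 3,4-bis-OTBS | C1/C=C(C)\C[C@@H]2O[C@@H]([C@H]3[C@@H](CCC(=O)[C@H]32)C(=C)OS(=O)(=O)C(F)(F)F)[C@@](C)(O[Si](C)(C)C(C)(C)C)[C@@H]1O[Si](C)(C)C(C)(C)C | intermediate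
26 | (11R) tertiary alcohol from 25: C11 methyl carbinol, OH cis to C9 | C1/C=C(C)\C[C@@H]2O[C@@H]([C@H]3[C@@H](CC[C@@](C)(O)[C@H]32)C(=C)OS(=O)(=O)C(F)(F)F)[C@@](C)(O[Si](C)(C)C(C)(C)C)[C@@H]1O[Si](C)(C)C(C)(C)C | intermediate
27 | C3,C4,C11-triol with C14 isopropenyl triflate | C1/C=C(C)\C[C@@H]2O[C@@H]([C@H]3[C@@H](CC[C@@](C)(O)[C@H]32)C(=C)OS(=O)(=O)C(F)(F)F)[C@@](C)(O)[C@@H]1O | intermediate
28 | octanoyl chloride | CCCCCCCC(=O)Cl | starting material
29 | C4 octanoate of 27 | C1/C=C(C)\C[C@@H]2O[C@@H]([C@H]3[C@@H](CC[C@@](C)(O)[C@H]32)C(=C)OS(=O)(=O)C(F)(F)F)[C@@](C)(O)[C@@H]1OC(=O)CCCCCCC | intermediate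
30 | α-methylidene lactone: target skeleton with C15=CH2 and Z C6=C7(CH3) in place of C6–OH/C7=CH2 | C1/C=C(C)\C[C@@H]2O[C@H]3[C@H]4[C@@H](CC[C@@](C)(O)[C@H]42)C(=C)C(=O)O[C@@]3(C)[C@@H]1OC(=O)CCCCCCC | intermediate
31 | (15R)-methyl lactone with Z C6=C7(CH3) olefin (6-deoxy olefin isomer of 33) | C1/C=C(C)\C[C@@H]2O[C@H]3[C@H]4[C@@H](CC[C@@](C)(O)[C@H]42)[C@@H](C)C(=O)O[C@@]3(C)[C@@H]1OC(=O)CCCCCCC | intermediate
32 | (6S)-6-hydroperoxide corresponding to 33 | C=C1C[C@@H]2O[C@H]3[C@H]4[C@@H](CC[C@@](C)(O)[C@H]42)[C@@H](C)C(=O)O[C@@]3(C)[C@H](OC(=O)CCCCCCC)C[C@@H]1OO | intermediate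
33 | target (1S,2S,3S,4R,6S,9S,10R,11R,14R,15R in eunicellin locants) | C=C1C[C@@H]2O[C@H]3[C@H]4[C@@H](CC[C@@](C)(O)[C@H]42)[C@@H](C)C(=O)O[C@@]3(C)[C@H](OC(=O)CCCCCCC)C[C@@H]1O | target

## Step count

Total steps: 19. Longest linear sequence: 19 (fully linear from methacrolein).

## Steps most likely to fail and fallbacks

Step 4 (protonation-triggered silyl-Prins cyclisation). It is unprecedented as a combination and could suffer protodesilylation, acrylate loss or erosion of ee through oxonia-Cope pathways. The fallback sets out from 4 and comes back at 7. It replaces the internal acrylate by an external, non-enolisable aldehyde: InCl3-promoted silyl-Prins reaction of 4 with ethyl glyoxylate in CH2Cl2 gives ethyl (2R,6S)-3-methyl-6-(prop-1-en-2-yl)-3,6-dihydro-2H-pyran-2-carboxylate F1 (2,6-cis by the same chair transition state). Saponification with LiOH gives the carboxylic acid F2. Activation with i-BuOCOCl/Et3N and CH2N2 gives the diazoketone F3. Wolff rearrangement with PhCO2Ag and Et3N in ethanol (Arndt–Eistert homologation, retention at C2) then delivers 7.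

Step 17 (carbonylative closure of a seven-membered lactone onto a tertiary alcohol). The acylpalladium may not be captured by the hindered C3 hydroxyl. The fallback sets out from 29 and comes back at 30. It separates carbonylation from ring closure: hydroxycarbonylation of 29 with Pd(OAc)2, PPh3, CO and KOAc in wet DMF gives the 2-substituted acrylic acid F4. Yamaguchi activation (2,4,6-trichlorobenzoyl chloride, Et3N, then DMAP in toluene under high dilution) then closes the lactone to 30.

Step 19 (Schenck ene reaction). Ring allylic hydrogens at C5 or C8 could compete with the methyl hydrogens, and the lactone and ester chain might alter the facial bias. The fallback sets out from 31 and comes back at 33. Epoxidation of the Z olefin with dimethyldioxirane in acetone at −20 °C on the same exo face gives the 6,7-epoxide F5. Base-induced epoxide-to-allylic-alcohol isomerisation with diethylaluminium 2,2,6,6-tetramethylpiperidide (Et2AlNC9H18) in benzene at 0 °C removes a proton from the C7 methyl by syn-elimination and gives 33 directly.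

## Further compounds

F1 | step 4 | ethyl (2R,6S)-3-methyl-6-(prop-1-en-2-yl)-3,6-dihydro-2H-pyran-2-carboxylate | C1[C@@H](C(C)=C)O[C@@H](C(=O)OCC)C(C)=C1
F2 | step 4 | (2R,6S)-3-methyl-6-(prop-1-en-2-yl)-3,6-dihydro-2H-pyran-2-carboxylic acid | C1[C@@H](C(C)=C)O[C@@H](C(=O)O)C(C)=C1
F3 | step 4 | 2-diazo-1-[(2R,6S)-3-methyl-6-(prop-1-en-2-yl)-3,6-dihydro-2H-pyran-2-yl]ethan-1-one | C1[C@@H](C(C)=C)O[C@@H](C(=O)C=[N+]=[N-])C(C)=C1
F4 | step 17 | 2-substituted acrylic acid from 29 (C14–C(=CH2)CO2H, C3–OH free, C4 octanoate) | C1/C=C(C)\C[C@@H]2O[C@@H]([C@H]3[C@@H](CC[C@@](C)(O)[C@H]32)C(=C)C(=O)O)[C@@](C)(O)[C@@H]1OC(=O)CCCCCCC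
F5 | step 19 | 6,7-epoxide of 31 (oxirane on the exo face, C6–O as in 33) | C[C@@]12C[C@@H]3O[C@H]4[C@H]5[C@@H](CC[C@@](C)(O)[C@H]53)[C@@H](C)C(=O)O[C@@]4(C)[C@H](OC(=O)CCCCCCC)C[C@@H]1O2
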